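The runs are calculated with constants of no real substance; scatter was added.

In a one-step world electrophile and nucleophile simply make product, one of each, and the second-order law is enough. This flask also sets acid free, so I asked what that acid costs.

the same everywhere: electrophile 36 mM; nucleophile 1.05 equiv

| flask | solid base | remark | time |
|---|---|---|---|
| dawn | 1.2 equiv | run made earlier |  |
| dusk | 2.7 equiv | run made earlier |  |
| birch | 2.00 equiv |  | 80 min |
| cedar | 2.60 equiv |  | 80 min |
| alder | 3.40 equiv |  | 80 min |

| run | time / min | electrophile / % | product / % |
|---|---|---|---|
| dawn | 15.0 | 90.9 | 6.6 |
| dawn | 30.0 | 85.9 | 13.7 |
| dawn | 40.0 | 82.2 | 17.3 |
| dawn | 60.0 | 76.3 | 23.7 |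
| dusk | 5.00 | 97.9 | 3.3 |
| dusk | 10.0 | 93.8 | 4.6 |
| dusk | 25.0 | 88.3 | 12.9 |
| dusk | 60.0 | 77.1 | 24.7 |

(each reading ± 0.5 percentage points)

- given per volume of solution although it is solid: solid base
- reactions considered so far: solid base <-> free base; electrophile + nucleophile -> acid set free + product; acid set free + free base <-> salt of the base; nucleophile + acid set free <-> protonated nucleophile
- at the start none of the solid base is in solution

* which of these there is most of at the end, counted by the electrophile in it, birch (electrophile / product)
* which of these there is most of at the end, counted by the electrophile in it, cedar (electrophile / product)
* which of these there is most of at the end, counted by the electrophile in it, alder (electrophile / product)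
* how much there is at the end of the one of these that leads, in percent of the electrophile charged: birch
* how much there is at the end of the one of these that leads, in percent of the electrophile charged: cedar
* how much there is at the end of the one of these that leads, in percent of the electrophile charged: alder

I let x be the fraction of the electrophile turned and b the nucleophile in equivalents, and took two extremes that integrate by hand. In the first, the base takes up each acid at once, so every electrophile turned costs one nucleophile. In the second, the acid always takes a nucleophile, so every electrophile turned costs two. In both, the rate of x is a constant κ times the electrophile left times the free nucleophile left.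

The four readings at 60.0 min gave a mean x of 23.8 %. From this the first extreme gave κ = 0.00491 /min and the second κ = 0.00581 /min. I carried the second value as the turning constant, the fraction of the charge turned per minute with electrophile and free nucleophile each at one full charge.

Carried to 80 min, the extremes left 70.6 % and 71.7 % of the electrophile, so electrophile stayed ahead of product. Each electrophile turned takes one nucleophile and its acid may take a second, so the real cost lies between one and two, and I took those two figures as estimates resting on one scattered mean, not as bounds. Going from 1.2 equiv to 2.7 equiv of solid base, electrophile stood at 76.3 % and 77.1 %, with readings good to 0.5 percentage points. I therefore reckoned birch, cedar and alder alike, though alder's 3.40 equiv lies beyond the tested range.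

The forecast put electrophile ahead at 70 %, 70 % and 70 %, holding that “the base loading does not set the rate here”.

Birch, cedar and alder gave electrophile ahead at 71.8 %, 71.8 % and 71.8 %.

    solid base ⇌ free base, rate k1*(cs1 - [free base]) while solid is left; crystals form when [free base] > cs1 (solubility = 4.30 mM, k = 0.00529 /min)
    electrophile + nucleophile → acid set free + product (k = 0.158 /M/min)
    acid set free + free base ⇌ salt of the base, settled at all times (K = 29.0 /M)
    nucleophile + acid set free ⇌ protonated nucleophile, settled at all times (K = 880 /M)

In alder at 80.0 min, 48 % of the nucleophile was left, and κ then gives a pseudo-first-order half-life of 3.95 h against the flask's 4.0 h, far longer than the 80 min of the run. For a neighbouring flask, alder with 2.60 equiv of nucleophile, the same κ at two nucleophiles per electrophile leaves 41.8 % of the electrophile, and that flask held 42.3 % of electrophile and 57.7 % of product.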